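Assumption: the SMILES is read as the trans-fused (1R,2S,6S,10S,3E,7E,11E)-6,10-diacetoxycembra-3,7,11,15(17)-tetraen-16,2-olide. Cembrane locants are used throughout: C1 = ring-fusion CH, C2 = lactone O–CH, C15/C16/C17 = lactone α-C/C=O/=CH2.

## Retrosynthetic overview

1. Target ⇒ macrocyclic trans-γ-lactone diol 16; the α-methylene is unmasked last (Mannich, acetylation, Hofmann elimination).
2. 16 ⇒ seco vinyl-lactone/vinyl iodide 15 by intramolecular B-alkyl Suzuki at C12–C13 (14-membered ring, formed last).
3. 15 ⇒ cyclopropane 13 by Wittig and retro-aldol/lactonisation (γ-lactone formed second); 13 ⇒ alkyne 12 + aldehyde 4 by Felkin alkenylalane addition (C2–C3).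
4. 4 ⇒ ozonolysis of 3 ⇒ Cu–bis(oxazoline) cyclopropanation of methyl 2-furoate (key step: dearomatisation; cyclopropane formed first; source of C1/C2 chirality).
5. 12 ⇒ catalytic propargylation (C5–C6) ⇒ vinylogous Mukaiyama aldol (C9–C10) of (E)-3-iodobut-2-enal with the prenal silyl dienol ether.

## Route

**Step 1 (key step)**
Reactants: 1 methyl furan-2-carboxylate; 2 ethyl diazoacetate
Product: 3, 6-ethyl 3-methyl (1S,5S,6S)-2-oxabicyclo[3.1.0]hex-3-ene-3,6-dicarboxylate (exo ester)
Conditions: Cu(OTf)2 (1 mol%), (S,S)-iPr-box (1.2 mol%), PhNHNH2 (cat.), CH2Cl2, 0 °C, slow addition of 2; recrystallise to ≥99% ee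
Reagents that add atoms: none besides 1 and 2
Why: Asymmetric Cu-carbene cyclopropanation of the furan 4,5-bond (remote from the ester) breaks the aromaticity; the ligand enantiomer is the one that gives the (1S,5S,6S) adduct, whose C5 becomes C1 (R) of the target.

**Step 2**
Reactants: 3
Product: 4, methyl (1S,2S,3S)-2-(ethoxycarbonyl)-3-formylcyclopropyl oxalate
Conditions: O3, CH2Cl2, −78 °C; Me2S
Reagents that add atoms: ozone, [O-][O+]=O
Why: Ozonolysis of the only C=C (the enol ether) gives the cyclopropanecarbaldehyde and converts the furoate carbon into an oxalate leaving group, with no stereocentre touched.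

**Step 3**
Reactants: 5 but-2-yn-1-ol
Product: 6, (E)-3-iodobut-2-en-1-ol
Conditions: i-Bu2AlH (1 equiv), THF, 0 °C; Cp2ZrCl2/i-Bu2AlH (Cp2Zr(H)Cl in situ), rt; I2, −78 → 0 °C
Reagents that add atoms: iodine, II
Why: syn-Hydrozirconation of the aluminium alkoxide places Zr on the methyl-bearing carbon, and iodinolysis with retention gives I trans to CH2OH (the future 11E geometry).

**Step 4**
Reactants: 6
Product: 7, (E)-3-iodobut-2-enal
Conditions: MnO2, CH2Cl2, rt (used as a solution)
Reagents that add atoms: none
Why: Chemoselective allylic oxidation; the vinyl iodide and alkene geometry are untouched.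

**Step 5**
Reactants: 8 3-methylbut-2-enal (prenal)
Product: 9, tert-butyldimethyl{[(1E)-3-methylbuta-1,3-dien-1-yl]oxy}silane
Conditions: TBSOTf, Et3N, Et2O, 0 °C → rt
Reagents that add atoms: TBSOTf, CC(C)(C)[Si](C)(C)OS(=O)(=O)C(F)(F)F
Why: Soft γ-enolisation/O-silylation gives the silyl dienol ether (O–CH=CH geometry is irrelevant).

**Step 6**
Reactants: 7; 9
Product: 10, (2E,5S,6E)-5-hydroxy-7-iodo-3-methylocta-2,6-dienal
Conditions: N-Ts-D-tryptophan/PhBCl2-derived oxazaborolidinone (1 equiv), i-PrOH, EtCN, −78 °C; aqueous work-up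
Reagents that add atoms: none besides 7 and 9 (silyl group lost)
Why: Enantioselective vinylogous Mukaiyama aldol of an aldehyde-derived dienolate: γ-attack through an open transition state (s-trans diene) gives the 2E enal, and the catalyst antipode is chosen for si-face attack, setting C10 (S).

**Step 7**
Reactants: 10; 11 allenylboronic acid pinacol ester
Product: 12, (4S,5E,8S,9E)-10-iodo-6-methylundeca-5,9-dien-1-yne-4,8-diol
Conditions: (S)-TRIP phosphoric acid (5 mol%), 4 Å MS, toluene, 0 °C
Reagents that add atoms: none besides 10 and 11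
Why: Chiral phosphoric acid-catalysed propargylboration (SE2′ through a six-membered transition state) on the si face of the enal sets C6 (S) under catalyst control; the free C10-OH and the vinyl iodide are tolerated.

**Step 8**
Reactants: 12; 4
Product: 13, methyl 2-(ethoxycarbonyl)-3-[(1S,2E,5S,6E,9S,10E)-1,5,9-trihydroxy-11-iodo-3,7-dimethyldodeca-2,6,10-trien-1-yl]cyclopropyl oxalate (cyclopropane configuration as in 4)
Conditions: 12, Me3Al (5 equiv), Cp2ZrCl2 (0.3 equiv), H2O (1.5 equiv), CH2Cl2, −20 °C; excess Me3Al removed in vacuo; then 4, CH2Cl2, −78 → 0 °C; Rochelle salt work-up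
Reagents that add atoms: trimethylaluminium, C[Al](C)C
Why: Zr-catalysed syn-methylalumination (Negishi carboalumination, diol carried as Al alkoxides) installs the C4 methyl and the 3E geometry; the alkenylalane then adds to the aldehyde chemoselectively in the Felkin–Anh sense on the cyclopropanecarbaldehyde (as in the known allylsilane additions to 4), setting C2 (S).

**Step 9**
Reactants: 13
Product: 14, trans-γ-lactone aldehyde: (2S,3R)-2-[(1E,4S,5E,8S,9E)-4,8-dihydroxy-10-iodo-2,6-dimethylundeca-1,5,9-trien-1-yl]-5-oxooxolane-3-carbaldehyde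
Conditions: Ba(OH)2·8H2O, MeOH, 0 °C; mild acid work-up
Reagents that add atoms: none
Why: Oxalate cleavage unmasks a donor–acceptor cyclopropanol that opens by retro-aldol; the C2-OH then lactonises onto the ethyl ester to give the trans lactone (C1 retains R and trans is also the thermodynamic epimer), with the formyl carbon becoming C14.

**Step 10**
Reactants: 14
Product: 15, trans-4-ethenyl-5-alkenyl-γ-butyrolactone (the CHO of 14 replaced by CH=CH2)
Conditions: Ph3P=CH2 (from Ph3PCH3Br/KHMDS, 3.5 equiv), THF, −78 → 0 °C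
Reagents that add atoms: methyltriphenylphosphonium bromide, C[P+](c1ccccc1)(c1ccccc1)c1ccccc1.[Br-]
Why: Wittig methylenation at low temperature (faster than enolisation or β-elimination of the lactone oxygen) adds C13; excess ylide accommodates the two free hydroxyls.

**Step 11**
Reactants: 15
Product: 16, 14-membered carbocyclic trans-γ-lactone diol (target skeleton with 6,10-OH and lactone α-CH2)
Conditions: 9-BBN (4 equiv), THF, rt; then syringe-pump addition into PdCl2(dppf) (20 mol%), AsPh3, Cs2CO3, DMF/THF/H2O, 45 °C, 2 mM; mild acid work-up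
Reagents that add atoms: none
Why: 9-BBN hydroborates only the monosubstituted vinyl group (B at C13), and intramolecular B-alkyl Suzuki–Miyaura coupling with the (E)-vinyl iodide closes C12–C13 with retention of the 11E geometry.

**Step 12**
Reactants: 16
Product: 17, α-(dimethylaminomethyl) lactone diol (Mannich base; C15 epimer trans to C1, inconsequential)
Conditions: LDA (3.5 equiv), THF, −78 °C; CH2=NMe2+ I−, −78 °C → rt
Reagents that add atoms: Eschenmoser's salt, C=[N+](C)C.[I-]
Why: Mannich reaction of the lactone enolate (the two alkoxides are spectators) adds C17 as a masked methylene.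

**Step 13**
Reactants: 17
Product: 18, 6,10-diacetate of 17
Conditions: Ac2O, pyridine, DMAP (cat.), CH2Cl2, 0 °C → rt
Reagents that add atoms: acetic anhydride, CC(=O)OC(C)=O
Why: Standard acylation of the two secondary allylic alcohols with retention; the tertiary amine is inert.

**Step 14**
Reactants: 18
Product: 19, target (CID11069750)
Conditions: MeI, THF, rt; then aqueous NaHCO3, CH2Cl2
Reagents that add atoms: none (the methyl leaves with NMe3)
Why: N-Quaternisation and Hofmann-type β-elimination reveal the α-methylene lactone under conditions that leave the acetates and the epimerisable centres untouched.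

## Compound list

1 | methyl furan-2-carboxylate | COC(=O)c1ccco1 | starting material
2 | ethyl diazoacetate | CCOC(=O)C=[N+]=[N-] | starting material
3 | 6-ethyl 3-methyl (1S,5S,6S)-2-oxabicyclo[3.1.0]hex-3-ene-3,6-dicarboxylate | CCOC(=O)[C@H]1[C@@H]2C=C(C(=O)OC)O[C@H]12 | intermediate
4 | methyl (1S,2S,3S)-2-(ethoxycarbonyl)-3-formylcyclopropyl oxalate | CCOC(=O)[C@H]1[C@H](C=O)[C@@H]1OC(=O)C(=O)OC | intermediate
5 | but-2-yn-1-ol | CC#CCO | starting material
6 | (E)-3-iodobut-2-en-1-ol | C/C(I)=C\CO | intermediate
7 | (E)-3-iodobut-2-enal | C/C(I)=C\C=O | intermediate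
8 | 3-methylbut-2-enal | CC(C)=CC=O | starting material
9 | tert-butyldimethyl{[(1E)-3-methylbuta-1,3-dien-1-yl]oxy}silane | C=C(C)/C=C/O[Si](C)(C)C(C)(C)C | intermediate
10 | (2E,5S,6E)-5-hydroxy-7-iodo-3-methylocta-2,6-dienal | O=C/C=C(\C)C[C@H](O)/C=C(/I)C | intermediate
11 | allenylboronic acid pinacol ester | C=C=CB1OC(C)(C)C(C)(C)O1 | starting material
12 | (4S,5E,8S,9E)-10-iodo-6-methylundeca-5,9-dien-1-yne-4,8-diol | C#CC[C@H](O)/C=C(\C)C[C@H](O)/C=C(/I)C | intermediate
13 | Felkin adduct: cyclopropyl oxalate/ethyl ester bearing the C2–C12 triol chain | CCOC(=O)[C@H]1[C@H]([C@@H](O)/C=C(\C)C[C@H](O)/C=C(\C)C[C@H](O)/C=C(/I)C)[C@@H]1OC(=O)C(=O)OC | intermediate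
14 | trans-γ-lactone aldehyde (C14 = CHO) | O=C[C@@H]1CC(=O)O[C@H]1/C=C(\C)C[C@H](O)/C=C(\C)C[C@H](O)/C=C(/I)C | intermediate
15 | trans-γ-lactone with C1-vinyl and C12 vinyl iodide | C=C[C@@H]1CC(=O)O[C@H]1/C=C(\C)C[C@H](O)/C=C(\C)C[C@H](O)/C=C(/I)C | intermediate
16 | macrocyclic lactone diol (α-CH2) | O=C1O[C@H]2/C=C(\C)C[C@H](O)/C=C(\C)C[C@H](O)/C=C(\C)CC[C@@H]2C1 | intermediate
17 | Mannich base diol | CN(C)CC1C(=O)O[C@H]2/C=C(\C)C[C@H](O)/C=C(\C)C[C@H](O)/C=C(\C)CC[C@H]12 | intermediate
18 | Mannich base diacetate | CN(C)CC1C(=O)O[C@H]2/C=C(\C)C[C@H](OC(C)=O)/C=C(\C)C[C@H](OC(C)=O)/C=C(\C)CC[C@H]12 | intermediate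
19 | (1R,2S,6S,10S,3E,7E,11E)-6,10-diacetoxycembra-3,7,11,15(17)-tetraen-16,2-olide | C=C1C(=O)O[C@H]2/C=C(\C)C[C@H](OC(C)=O)/C=C(\C)C[C@H](OC(C)=O)/C=C(\C)CC[C@H]12 | target

## Step count

Total: 14 steps. Longest linear sequence: 11 steps (3, 4, 6, 7, 8, 9, 10, 11, 12, 13, 14).

## Steps most likely to fail

- **Step 8 (alkenylalane addition to 4).** Alkenylalanes are untested on this oxalate-bearing aldehyde, so chemoselectivity and Felkin selectivity are uncertain. Fallback: switch to Cr/Ni (Nozaki–Hiyama–Kishi) coupling. Quench the alane with I2 to the C3 alkenyl iodide and carry C12 as the less reactive alkenyl bromide (NBS quench in step 3), so only the iodide couples with 4.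
- **Step 11 (B-alkyl Suzuki macrocyclisation on the free diol).** Ring closure may lose to oligomerisation or protodeboronation. Fallback: convert the C13 borane to the primary iodide (diol as bis-TES ether) and close C12–C13 by Ni-catalysed reductive alkyl iodide/alkenyl iodide cross-electrophile coupling, which needs no base or boron.
- **Step 6 (vinylogous aldol on an enal electrophile).** Enantioselectivity and 2E selectivity may be modest. Fallback: replace it with a second propargylation/carboalumination cycle: propargylate 7 as in step 7, then Me3Al/Cp2ZrCl2 and formylation of the alkenylalane (DMF, or (CH2O)n then MnO2) to reach 10. This costs one or two extra steps.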